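**Plan**

- Retrosynthesis (eudesmane numbering C1–C15): cut the C15–O ester bond (Mitsunobu), C11=C13 (Mannich methylenation) and C4–C15 (hydroxymethyl Stille coupling of the Δ3 enol triflate) to reach a 4-oxo trans-decalin. Open its ring B at C5–C10 and C6–C7 together (retro-Diels–Alder) to an acyclic trienone, then cut C4–C5 (vinyl Grignard), C8–C9 (Suzuki) and C1–C10 (carbocupration of propyne).
- Forward: a C1–C4 chloro acetal, propyne, a C7/C8/C11/C12 boronate and a vinyl unit are joined to the chain C6=C5–C4(=O)–C3–C2–C1–C10(Me)=C9–C8=C7–C11–C12. Rings A and B then form in the same operation, ring A through the C1–C4 tether and ring B as the cycloadduct ring.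
- Enabling feature: ring B (C5–C10) is an unfunctionalised cyclohexane whose C5–C6 edge lies next to C4, and C4 ends sp2 (C3=C4–C15). C4 can therefore pass through a ketone that activates C5=C6 as dienophile towards the C7=C8–C9=C10 diene, later makes C5 epimerisable, and finally carries C15 through its enol triflate.
- Stereochemistry: the (3E,5Z)-diene (Z from syn-carbocupration) places C7 and C10 substituents cis in the cycloaddition. A chiral oxazaborolidinium catalyst is proposed for the absolute sense. The cis ring fusion forced by the Z-diene is corrected to trans by equilibrating C5 next to the ketone. The Z-cinnamate comes in intact from (Z)-4-hydroxycinnamic acid.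

Key step: step 7

Remark on the chemistry: atoms are numbered as in eudesmanes (C14 angular methyl, C15 on C4, C11–C13 the acrylate unit); (Z)-4-hydroxycinnamic acid is used as purchased and every Z-cinnamate is handled with exclusion of light.

Step 1
Reactants: 1 tert-butyl but-3-enoate; 2 2-ethenyl-4,4,5,5-tetramethyl-1,3,2-dioxaborolane (vinylboronic acid pinacol ester)
Product: 3 tert-butyl (3E)-4-(4,4,5,5-tetramethyl-1,3,2-dioxaborolan-2-yl)but-3-enoate
Conditions: second-generation Grubbs catalyst RuCl2(=CHPh)(PCy3)(H2IMes) (3 mol %), CH2Cl2, 40 °C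
Reagents that add atoms: none
Why: Olefin cross-metathesis of a terminal alkene with the vinylboronate should be E-selective because the boronate and the chain avoid each other in the ruthenacyclobutane, and loss of ethene drives it.

Step 2
Reactants: 4 2-(3-chloropropyl)-1,3-dioxolane; 5 propyne
Product: 8 2-[(4Z)-5-iodo-4-methylpent-4-en-1-yl]-1,3-dioxolane, via Grignard reagent 6 (not isolated), via alkenylcopper 7 (not isolated)
Conditions: Mg (activated), Et2O, reflux; CuBr·SMe2, Et2O/Me2S, −45 °C; propyne, −25 °C; I2, −78 → 0 °C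
Reagents that add atoms: iodine, [I][I]
Why: Normant carbocupration, in which the alkylcopper adds syn across propyne with copper on the terminal carbon and iodinolysis with retention leaves iodine cis to the chain, so the Z-trisubstituted alkene (C9=C10 with C14) is fixed here.

Step 3
Reactants: 8 2-[(4Z)-5-iodo-4-methylpent-4-en-1-yl]-1,3-dioxolane; 3 tert-butyl (3E)-4-(4,4,5,5-tetramethyl-1,3,2-dioxaborolan-2-yl)but-3-enoate
Product: 9 tert-butyl (3E,5Z)-9-(1,3-dioxolan-2-yl)-6-methylnona-3,5-dienoate
Conditions: PdCl2(dppf) (5 mol %), K3PO4, THF/H2O, 23 °C, degassed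
Reagents that add atoms: none
Why: Suzuki–Miyaura coupling joins C8 to C9 with retention of both alkene geometries, and the mild phosphate base at room temperature is chosen to keep the β,γ-unsaturated ester out of conjugation.

Step 4
Reactants: 9 tert-butyl (3E,5Z)-9-(1,3-dioxolan-2-yl)-6-methylnona-3,5-dienoate
Product: 10 tert-butyl (3E,5Z)-6-methyl-10-oxodeca-3,5-dienoate
Conditions: PPTS (0.2 equiv), acetone/H2O 9:1, 55 °C
Reagents that add atoms: water, O
Why: Mild acid-catalysed hydrolysis of the dioxolane should free the C4 aldehyde without touching the tert-butyl ester or the diene geometry.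

Step 5
Reactants: 10 tert-butyl (3E,5Z)-6-methyl-10-oxodeca-3,5-dienoate; 11 ethenylmagnesium bromide (CH2=CHMgBr)
Product: 12 tert-butyl (3E,5Z)-10-hydroxy-6-methyldodeca-3,5,11-trienoate (racemic carbinol)
Conditions: THF, −78 °C; aqueous NH4Cl
Reagents that add atoms: none
Why: Grignard 1,2-addition to the aldehyde at low temperature should outrun enolisation and attack on the hindered tert-butyl ester, and the racemic carbinol centre is erased in the next step.

Step 6
Reactants: 12 tert-butyl (3E,5Z)-10-hydroxy-6-methyldodeca-3,5,11-trienoate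
Product: 13 tert-butyl (3E,5Z)-6-methyl-10-oxododeca-3,5,11-trienoate
Conditions: Dess–Martin periodinane, NaHCO3, CH2Cl2, 0 °C; used at once
Reagents that add atoms: none
Why: Dess–Martin oxidation of the secondary allylic alcohol gives the vinyl ketone under neutral, non-nucleophilic conditions that spare the diene and the skipped ester.

Step 7
Reactants: 13 tert-butyl (3E,5Z)-6-methyl-10-oxododeca-3,5,11-trienoate
Product: 14 tert-butyl 2-[(2R,4aR,8aS)-4a-methyl-8-oxo-1,2,4a,5,6,7,8,8a-octahydronaphthalen-2-yl]acetate (cis-fused, 5β-H, 10β-methyl, 7β-side chain, C8=C9)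
Conditions: B-(o-tolyl)oxazaborolidinium bis(trifluoromethanesulfonyl)imide [from the α,α-diphenylprolinol-derived oxazaborolidine and HNTf2] (20 mol %, enantiomer giving 14), CH2Cl2 (0.02 M), −78 → −20 °C
Reagents that add atoms: none
Why: Proposed new method: the boron Lewis acid binds the C4 ketone and lowers the LUMO of the C5=C6 vinyl group, which then adds suprafacially across C7 and C10 of the (3E,5Z)-diene in one asynchronous [4+2] transition state in which C6–C7 leads and C5–C10 lags with allyl-cation character at the methyl-bearing C10, so that the quaternary centre forms late and no separate ten-membered ring closure is needed. The closest known reaction types are the oxazaborolidinium-catalysed enantioselective Diels–Alder reactions of vinyl ketones and of trienals and the Lewis-acid-promoted intramolecular Diels–Alder reaction of (Z)-dienes, which have not been shown together on an in-chain trienone with a fully substituted diene terminus. Ring B closes as the six-membered ring of the cycloaddition array and holds both new bonds, and ring A closes through the four-atom tether C1–C4 as a six-membered ring by a type 1, tether-exo mode. C7 and C10 are controlled by the diene geometry, because the two outside groups (CH2CO2tBu on C7, methyl on C10) must end cis on ring B, and C5 is controlled by the tether on the inside position of C10, which can reach only the cis-fused transition state (5β-H, to be corrected in step 8). The absolute sense is left to the catalyst, whose B-aryl group covers one face of the bound s-trans enone; both antipodes are equally available and the one that gives 14 is used. The step needs enone face selectivity and periselectivity, and the latter is secured by the substrate, since the tether lets only the C7=C8–C9=C10 diene reach the vinyl ketone and the bulky tert-butyl ester keeps the Lewis acid on the ketone.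

Step 8
Reactants: 14 tert-butyl 2-[(2R,4aR,8aS)-4a-methyl-8-oxo-1,2,4a,5,6,7,8,8a-octahydronaphthalen-2-yl]acetate
Product: 16 tert-butyl 2-[(2R,4aR,8aR)-4a-methyl-8-oxodecahydronaphthalen-2-yl]acetate (trans-fused), via cis-fused ketone 15 (not isolated)
Conditions: [Ir(cod)(PCy3)(py)]PF6 (3 mol %), H2 (1 atm), CH2Cl2, 23 °C; then DBU (0.5 equiv), PhMe, 60 °C
Reagents that add atoms: none
Why: Homogeneous iridium-catalysed hydrogenation should saturate the C8=C9 alkene without double-bond migration so that C7 is kept, and DBU then equilibrates C5 through the enolate to the more stable trans-decalone with axial angular methyl and equatorial C7 chain.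

Step 9
Reactants: 16 tert-butyl 2-[(2R,4aR,8aR)-4a-methyl-8-oxodecahydronaphthalen-2-yl]acetate
Product: 17 tert-butyl 2-[(2R,4aS,8aR)-4a-methyl-8-(trifluoromethanesulfonyloxy)-1,2,3,4,4a,5,6,8a-octahydronaphthalen-2-yl]acetate
Conditions: KN(SiMe3)2 (1.1 equiv), THF, −78 °C; PhNTf2, −78 → 0 °C
Reagents that add atoms: N-phenylbis(trifluoromethanesulfonimide), O=S(=O)(N(c1ccccc1)S(=O)(=O)C(F)(F)F)C(F)(F)F
Why: Kinetic deprotonation by the hindered amide at the C3 methylene, not at the C5 methine and ahead of the less acidic ester, followed by O-triflation should give the Δ3 enol triflate regioselectively.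

Step 10
Reactants: 17 tert-butyl 2-[(2R,4aS,8aR)-4a-methyl-8-(trifluoromethanesulfonyloxy)-1,2,3,4,4a,5,6,8a-octahydronaphthalen-2-yl]acetate
Product: 18 tert-butyl 2-[(2R,4aS,8aR)-8-(hydroxymethyl)-4a-methyl-1,2,3,4,4a,5,6,8a-octahydronaphthalen-2-yl]acetate
Conditions: Bu3SnCH2OH (1.5 equiv), Pd(PPh3)4 (10 mol %), LiCl (3 equiv), 1,4-dioxane, 100 °C
Reagents that add atoms: (tributylstannyl)methanol, CCCC[Sn](CCCC)(CCCC)CO
Why: Stille coupling of the enol triflate with the hydroxymethylstannane, with LiCl to assist transmetalation, installs C15 as the allylic alcohol with the alkene held at C3=C4.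

Step 11
Reactants: 18 tert-butyl 2-[(2R,4aS,8aR)-8-(hydroxymethyl)-4a-methyl-1,2,3,4,4a,5,6,8a-octahydronaphthalen-2-yl]acetate
Product: 21 tert-butyl 2-[(2R,4aR,8aR)-8-(hydroxymethyl)-4a-methyl-1,2,3,4,4a,5,6,8a-octahydronaphthalen-2-yl]prop-2-enoate, via Mannich base 19 (not isolated), via ammonium iodide 20 (not isolated)
Conditions: LiN(iPr)2 (2.3 equiv), THF, −78 °C; CH2=NMe2+ I−, −78 → 0 °C, aqueous NaHCO3 work-up; MeI, MeOH, 23 °C; DBU, CH2Cl2, 0 → 23 °C
Reagents that add atoms: N,N-dimethylmethyleneiminium iodide (Eschenmoser's salt), C=[N+](C)C.[I-]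
Why: Mannich α-methylenation, in which the ester enolate (the second equivalent of base sits on the alkoxide) is aminomethylated and quaternisation followed by base-induced β-elimination can give only the C11=C13 methylene.

Step 12
Reactants: 21 tert-butyl 2-[(2R,4aR,8aR)-8-(hydroxymethyl)-4a-methyl-1,2,3,4,4a,5,6,8a-octahydronaphthalen-2-yl]prop-2-enoate; 22 (2Z)-3-(4-hydroxyphenyl)prop-2-enoic acid ((Z)-4-hydroxycinnamic acid)
Product: 23 tert-butyl 2-[(2R,4aR,8aR)-8-({[(2Z)-3-(4-hydroxyphenyl)prop-2-enoyl]oxy}methyl)-4a-methyl-1,2,3,4,4a,5,6,8a-octahydronaphthalen-2-yl]prop-2-enoate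
Conditions: PPh3, DIAD, THF, 0 → 23 °C, dark
Reagents that add atoms: none
Why: Mitsunobu esterification activates the primary allylic alcohol so that the carboxylate, far more acidic than the phenol, should attack C15 by SN2 under neutral conditions that keep the Z alkene.

Step 13
Reactants: 23 tert-butyl 2-[(2R,4aR,8aR)-8-({[(2Z)-3-(4-hydroxyphenyl)prop-2-enoyl]oxy}methyl)-4a-methyl-1,2,3,4,4a,5,6,8a-octahydronaphthalen-2-yl]prop-2-enoate
Product: 24 2-[(2R,4aR,8aR)-8-({[(2Z)-3-(4-hydroxyphenyl)prop-2-enoyl]oxy}methyl)-4a-methyl-1,2,3,4,4a,5,6,8a-octahydronaphthalen-2-yl]prop-2-enoic acid (target, CNP0183482.1)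
Conditions: CF3CO2H/CH2Cl2 1:4, 0 °C, dark
Reagents that add atoms: none
Why: Acidolysis of the tert-butyl ester with loss of 2-methylpropene should free the acrylic acid while the allylic Z-coumarate ester and the phenol stay intact.

**Compound list**

1 | tert-butyl but-3-enoate | C=CCC(=O)OC(C)(C)C | starting material
2 | 2-ethenyl-4,4,5,5-tetramethyl-1,3,2-dioxaborolane | C=CB1OC(C)(C)C(C)(C)O1 | starting material
3 | tert-butyl (3E)-4-(4,4,5,5-tetramethyl-1,3,2-dioxaborolan-2-yl)but-3-enoate | CC(C)(C)OC(=O)C/C=C/B1OC(C)(C)C(C)(C)O1 | intermediate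
4 | 2-(3-chloropropyl)-1,3-dioxolane | ClCCCC1OCCO1 | starting material
5 | propyne | CC#C | starting material
6 | [3-(1,3-dioxolan-2-yl)propyl]magnesium chloride | Cl[Mg]CCCC1OCCO1 | intermediate
7 | [(1Z)-5-(1,3-dioxolan-2-yl)-2-methylpent-1-en-1-yl]copper (magnesium halide complex) | [Cu]/C=C(/C)CCCC1OCCO1 | intermediate
8 | 2-[(4Z)-5-iodo-4-methylpent-4-en-1-yl]-1,3-dioxolane | I/C=C(/C)CCCC1OCCO1 | intermediate
9 | tert-butyl (3E,5Z)-9-(1,3-dioxolan-2-yl)-6-methylnona-3,5-dienoate | CC(C)(C)OC(=O)C/C=C/C=C(/C)CCCC1OCCO1 | intermediate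
10 | tert-butyl (3E,5Z)-6-methyl-10-oxodeca-3,5-dienoate | CC(C)(C)OC(=O)C/C=C/C=C(/C)CCCC=O | intermediate
11 | ethenylmagnesium bromide | C=C[Mg]Br | starting material
12 | tert-butyl (3E,5Z)-10-hydroxy-6-methyldodeca-3,5,11-trienoate (racemic carbinol) | CC(C)(C)OC(=O)C/C=C/C=C(/C)CCCC(O)C=C | intermediate
13 | tert-butyl (3E,5Z)-6-methyl-10-oxododeca-3,5,11-trienoate | CC(C)(C)OC(=O)C/C=C/C=C(/C)CCCC(=O)C=C | intermediate
14 | tert-butyl 2-[(2R,4aR,8aS)-4a-methyl-8-oxo-1,2,4a,5,6,7,8,8a-octahydronaphthalen-2-yl]acetate (cis-fused) | CC(C)(C)OC(=O)C[C@@H]1C=C[C@@]2(C)CCCC(=O)[C@H]2C1 | intermediate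
15 | tert-butyl 2-[(2R,4aR,8aS)-4a-methyl-8-oxodecahydronaphthalen-2-yl]acetate (cis-fused) | CC(C)(C)OC(=O)C[C@@H]1CC[C@@]2(C)CCCC(=O)[C@H]2C1 | intermediate
16 | tert-butyl 2-[(2R,4aR,8aR)-4a-methyl-8-oxodecahydronaphthalen-2-yl]acetate (trans-fused) | CC(C)(C)OC(=O)C[C@@H]1CC[C@@]2(C)CCCC(=O)[C@@H]2C1 | intermediate
17 | tert-butyl 2-[(2R,4aS,8aR)-4a-methyl-8-(trifluoromethanesulfonyloxy)-1,2,3,4,4a,5,6,8a-octahydronaphthalen-2-yl]acetate | CC(C)(C)OC(=O)C[C@@H]1CC[C@@]2(C)CCC=C(OS(=O)(=O)C(F)(F)F)[C@@H]2C1 | intermediate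
18 | tert-butyl 2-[(2R,4aS,8aR)-8-(hydroxymethyl)-4a-methyl-1,2,3,4,4a,5,6,8a-octahydronaphthalen-2-yl]acetate | CC(C)(C)OC(=O)C[C@@H]1CC[C@@]2(C)CCC=C(CO)[C@@H]2C1 | intermediate
19 | Mannich base of 18: dimethylaminomethyl group on the ester α-carbon (epimers at that carbon) | CC(C)(C)OC(=O)C(CN(C)C)[C@@H]1CC[C@@]2(C)CCC=C(CO)[C@@H]2C1 | intermediate
20 | trimethylammonium iodide of 19 | CC(C)(C)OC(=O)C(C[N+](C)(C)C)[C@@H]1CC[C@@]2(C)CCC=C(CO)[C@@H]2C1.[I-] | intermediate
21 | tert-butyl 2-[(2R,4aR,8aR)-8-(hydroxymethyl)-4a-methyl-1,2,3,4,4a,5,6,8a-octahydronaphthalen-2-yl]prop-2-enoate | C=C(C(=O)OC(C)(C)C)[C@@H]1CC[C@@]2(C)CCC=C(CO)[C@@H]2C1 | intermediate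
22 | (2Z)-3-(4-hydroxyphenyl)prop-2-enoic acid | OC(=O)/C=C\c1ccc(O)cc1 | starting material
23 | tert-butyl 2-[(2R,4aR,8aR)-8-({[(2Z)-3-(4-hydroxyphenyl)prop-2-enoyl]oxy}methyl)-4a-methyl-1,2,3,4,4a,5,6,8a-octahydronaphthalen-2-yl]prop-2-enoate | C=C(C(=O)OC(C)(C)C)[C@@H]1CC[C@@]2(C)CCC=C(COC(=O)/C=C\c3ccc(O)cc3)[C@@H]2C1 | intermediate
24 | 2-[(2R,4aR,8aR)-8-({[(2Z)-3-(4-hydroxyphenyl)prop-2-enoyl]oxy}methyl)-4a-methyl-1,2,3,4,4a,5,6,8a-octahydronaphthalen-2-yl]prop-2-enoic acid | C=C(C(=O)O)[C@@H]1CC[C@@]2(C)CCC=C(COC(=O)/C=C\c3ccc(O)cc3)[C@@H]2C1 | target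

**Count and risks**

Total step count: 13. Longest linear sequence: 12 steps (4 to 24, steps 2–13).

Steps most likely to fail:

1. Step 7. The bound catalyst may fail to tell the two enone faces apart in a tether-constrained, ketone-exo transition state, or the cycloaddition may stall at the fully substituted diene terminus while the vinyl ketone polymerises. Fallback with known chemistry: setting out from 13, the cycloaddition is driven with the achiral Lewis acid MeAlCl2 (CH2Cl2, −78 → −20 °C), the established promoter for intramolecular Diels–Alder reactions of (Z)-dienes with in-chain carbonyl activation. This should give the same cis-fused adduct as a racemate, that is 14 together with the mirror-image adduct F1. Step 8 applied to the pair passes through 15 and the mirror-image cis-fused ketone F2 and gives 16 together with the mirror-image trans-fused ketone F3. The two are separated by preparative chromatography on a chiral stationary phase, and the route is rejoined at 16.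

2. Step 12. The phenol may compete as nucleophile, or reversible addition of the phosphine to the cinnamic acid may erode the Z geometry during activation. Fallback: setting out from 21, carbodiimide esterification (EDC·HCl, DMAP, CH2Cl2) with bis(2,2,2-trifluoroethyl)phosphonoacetic acid gives the phosphonoacetate ester F4. Still–Gennari olefination with 4-tert-butoxybenzaldehyde (KN(SiMe3)2, 18-crown-6, THF, −78 °C) builds the Z alkene on the substrate and gives the aryl tert-butyl ether F5. CF3CO2H/CH2Cl2 then removes both tert-butyl groups, so the fallback comes back to the route at 24.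

3. Step 13. Acid may isomerise the push–pull Z alkene, ionise the allylic ester or tert-butylate the phenol. Fallback: the Z alkene is made last under neutral conditions. Setting out from 21, Mitsunobu esterification with 3-(4-hydroxyphenyl)prop-2-ynoic acid gives the ynoate ester F6. Acidolysis of the tert-butyl ester at this stage, where no Z alkene is present, gives the ynoate acid F7. Syn-semihydrogenation over Lindlar catalyst (Pd/CaCO3 poisoned with Pb(OAc)2, quinoline, H2, EtOAc, dark) then gives 24, where the route is rejoined.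

Further compounds
F1 | step 7 | tert-butyl 2-[(2S,4aS,8aR)-4a-methyl-8-oxo-1,2,4a,5,6,7,8,8a-octahydronaphthalen-2-yl]acetate (enantiomer of 14) | CC(C)(C)OC(=O)C[C@H]1C=C[C@]2(C)CCCC(=O)[C@@H]2C1
F2 | step 7 | tert-butyl 2-[(2S,4aS,8aR)-4a-methyl-8-oxodecahydronaphthalen-2-yl]acetate (enantiomer of 15) | CC(C)(C)OC(=O)C[C@H]1CC[C@]2(C)CCCC(=O)[C@@H]2C1
F3 | step 7 | tert-butyl 2-[(2S,4aS,8aS)-4a-methyl-8-oxodecahydronaphthalen-2-yl]acetate (enantiomer of 16) | CC(C)(C)OC(=O)C[C@H]1CC[C@]2(C)CCCC(=O)[C@H]2C1
F4 | step 12 | bis(2,2,2-trifluoroethyl)phosphonoacetate ester of 21 at C15–O | C=C(C(=O)OC(C)(C)C)[C@@H]1CC[C@@]2(C)CCC=C(COC(=O)CP(=O)(OCC(F)(F)F)OCC(F)(F)F)[C@@H]2C1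
F5 | step 12 | (2Z)-3-(4-tert-butoxyphenyl)prop-2-enoate ester of 21 at C15–O | C=C(C(=O)OC(C)(C)C)[C@@H]1CC[C@@]2(C)CCC=C(COC(=O)/C=C\c3ccc(OC(C)(C)C)cc3)[C@@H]2C1
F6 | step 13 | 3-(4-hydroxyphenyl)prop-2-ynoate ester of 21 at C15–O | C=C(C(=O)OC(C)(C)C)[C@@H]1CC[C@@]2(C)CCC=C(COC(=O)C#Cc3ccc(O)cc3)[C@@H]2C1
F7 | step 13 | 2-[(2R,4aR,8aR)-8-({[3-(4-hydroxyphenyl)prop-2-ynoyl]oxy}methyl)-4a-methyl-1,2,3,4,4a,5,6,8a-octahydronaphthalen-2-yl]prop-2-enoic acid | C=C(C(=O)O)[C@@H]1CC[C@@]2(C)CCC=C(COC(=O)C#Cc3ccc(O)cc3)[C@@H]2C1
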